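Its constants come from no measurement; no experiment stands behind them.

The winter flask starts from a route ratio of 1.05, catalysed rate over side rate.

| flask | starting material | free catalyst | temperature | time |
|---|---|---|---|---|
| spring | 1.5 M | 7.5 mM | 5 °C | 25 min |
| autumn | 1.5 M | 7.5 mM | −15 °C | 25 min |
| winter | 1.5 M | 7.5 mM | 25 °C | 25 min |

    starting material + free catalyst → free catalyst + target (k1 = 130 M⁻¹ min⁻¹, Ea1 = 58.0 kJ mol⁻¹)
    starting material → side product (k2 = 0.93 min⁻¹, Ea2 = 79.0 kJ mol⁻¹)
    free catalyst + target → spent catalyst (k3 = 0.12 M⁻¹ min⁻¹, Ea3 = 76.0 kJ mol⁻¹)
    (constants at 25 °C)

- at 25 °C the constants are as listed, elsewhere as the activation energies make them

- the flask with the highest amount of target, in percent of the starting material charged ("all alike" if they lie within 1.5 percentage points) (spring / autumn / winter / all alike)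
- final target, as a percentage of the starting material charged, in spring
- final target, as a percentage of the starting material charged, in autumn
- final target, as a percentage of the starting material charged, in winter

Starting material leaves by two routes, the catalysed step to target and the side step to side product. Both rates carry starting material to the first power, so their quotient loses it, and time drops out as well while free catalyst stands at its charge. What stays is the route ratio, the catalysed rate constant times free catalyst over the side rate constant, a selectivity factor. Of each portion converted, the share ratio/(1 + ratio) becomes target, so winter gives 51.2%.

But the side step climbs more steeply with temperature than the catalysed step, by 21.0 kJ mol⁻¹. So the ratio grows on cooling. At the start of spring it is 1.9, a share of 65.8%. The catalysed step speeds up 38-fold from autumn to winter, and scaling that factor by the energy gap puts the autumn ratio at 3.90, a share of 79.6%.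

The third step takes one target per catalyst, and the catalyst charge is 0.500% of the starting material, so this reckoning sets it aside and holds free catalyst at its charge.

Shares still need conversion. Winter's starting material lives 0.525 min, shorter than the time. Autumn is pseudo-first-order at 0.0326 min⁻¹, so this reckoning gives 44.4% there. Spring is assumed converted, and its share is higher than winter's.

The forecast says spring, with 65% in spring, 44.3% in autumn and 50% in winter, and holds that “catalyst death by target costs under a percentage point anywhere”. Its spring value lies just below this reckoning's.

The simulation gives spring the most target: 65.1% in spring, 44.3% in autumn, 50.1% in winter.

The winter flask ends at 50.1% mainly because of the side step: with that step taken away, target reaches 99.3%. A neighbour of spring with free catalyst cut to 0.0019 M starts from a ratio of 0.488, so a share of 32.8%. That neighbour flask ends with 31.4% target and 3.18% starting material left.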